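The quinone-methide carbocycle (ring A: C4a, C5, C6, C7, C8, C8a) is a masked resorcinol in which C7 lies between C6–OH and C8=O. C7 is therefore treated as the α-carbon of a C8 ketone that is acylated by a C6 ester. The same pattern recurs in the isochromanone (ring B), and the bridging CH(CH3) with C7 and C7′ is the chain of (R)-3-methylglutarate. Both carboxyl arms are extended to β-keto esters and joined to one triketide-lactone triflate (C3/C4 pair, C5 methyl, C6). In the key step methoxide opens both lactones of an open-chain 1,5-diketone capped by two dihydropyranones, and a double Claisen cyclization aromatizes rings A and B at once; orthoformate finally installs C1.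

Key step: step 7

Remark: isochromene numbering is used throughout (O2, C1, C3, C4, C4a, C5–C8, C8a; primed locants for the lactone unit); hemiester 7 is assumed to be purchasable, and the target is drawn as its C8-oxo/C6-hydroxy tautomer.

Step 1
Reactants: 1 ethyl (R)-3-hydroxybutanoate
Product: 2 ethyl (2R,3R)-3-hydroxy-2-methylbutanoate
Conditions: LiN(iPr)2 (2.2 equiv), THF, −50 → −20 °C; MeI, DMPU, −78 → 0 °C
Reagents that add atoms: methyl iodide, CI
Why: Fráter–Seebach alkylation, in which the chelated alkoxide–enolate dianion is methylated on the face away from the C3 methyl group, so the purchased C3 centre relays the new C2 centre (anti, 2R,3R) by substrate control.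

Step 2
Reactants: 2 ethyl (2R,3R)-3-hydroxy-2-methylbutanoate; 3 tert-butyl propionate
Product: 5 (5R,6R)-4-hydroxy-3,5,6-trimethyl-5,6-dihydro-2H-pyran-2-one, via tert-butyl hydroxy keto ester 4 (not isolated)
Conditions: LiN(iPr)2 and 3 (3.5 equiv each), THF, −78 → −20 °C; AcOH; then TFA/CH2Cl2 (1:4), rt
Reagents that add atoms: none
Why: Crossed Claisen condensation of the unprotected β-hydroxy ester with excess lithium ester enolate (alkoxide and product enolate are spectators, so the centre next to the new ketone is not deprotonated), followed by acidolysis of the tert-butyl ester and lactonization to the trans-5,6-dimethyl lactone, which should also be the thermodynamic isomer.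

Step 3
Reactants: 5 (5R,6R)-4-hydroxy-3,5,6-trimethyl-5,6-dihydro-2H-pyran-2-one
Product: 6 (5R,6R)-3,5,6-trimethyl-2-oxo-5,6-dihydro-2H-pyran-4-yl trifluoromethanesulfonate
Conditions: Tf2O, Et3N, CH2Cl2, −78 °C
Reagents that add atoms: triflic anhydride, O=S(=O)(OS(=O)(=O)C(F)(F)F)C(F)(F)F
Why: O-sulfonylation of the vinylogous acid at the C4 enol oxygen gives the vinylogous acyl triflate without touching either stereocentre.

Step 4
Reactants: 7 (R)-5-methoxy-3-methyl-5-oxopentanoic acid [(R)-methyl hydrogen 3-methylglutarate]; 8 potassium 3-methoxy-3-oxopropanoate (potassium monomethyl malonate)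
Product: 10 dimethyl (3R)-3-methyl-5-oxoheptanedioate, via acyl imidazolide 9 (not isolated)
Conditions: CDI, THF, rt; then 8, MgCl2, Et3N, MeCN, rt; 1 M aq. HCl
Reagents that add atoms: none
Why: Masamune–Brooks chain extension, in which the acyl imidazolide of the free acid arm C-acylates the magnesium malonate and decarboxylates to the β-keto ester, leaving the methyl ester arm and the β-stereocentre untouched.

Step 5
Reactants: 10 dimethyl (3R)-3-methyl-5-oxoheptanedioate; 11 tert-butyl acetate
Product: 12 1-tert-butyl 9-methyl (5R)-5-methyl-3,7-dioxononanedioate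
Conditions: LiN(iPr)2 and 11 (4.5 equiv each), THF, −78 → −40 °C; AcOH
Reagents that add atoms: none
Why: Crossed Claisen condensation in which the β-keto ester of 10 is protected in situ as its enolate, so the excess acetate enolate should attack only the terminal methyl ester; the two arms (later ring A and ring B) then differ only in their ester groups.

Step 6
Reactants: 12 1-tert-butyl 9-methyl (5R)-5-methyl-3,7-dioxononanedioate; 6 (5R,6R)-3,5,6-trimethyl-2-oxo-5,6-dihydro-2H-pyran-4-yl trifluoromethanesulfonate (2.2 equiv)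
Product: 14 methyl (5S)-5-methyl-3,7-dioxo-2,8-bis[(2R,3S)-2,3,5-trimethyl-6-oxo-3,6-dihydro-2H-pyran-4-yl]octanoate (epimers at C2), via tert-butyl ester bis-adduct 13 (not isolated)
Conditions: NaH (4.4 equiv), THF–DMF, 0 °C; 6, 0 °C → rt; then TFA/CH2Cl2 (1:3), rt
Reagents that add atoms: none
Why: Nucleophilic vinylic substitution (addition–elimination) of both sodium β-keto ester enolates at the triflate-bearing β-carbon of 6, followed by acidolysis of the tert-butyl ester and decarboxylation of the vinylogous β-keto acid, frees C8a in the ring-A arm while the ring-B arm keeps its methyl ester (future C1′); no stereocentre of the product skeleton is formed or touched.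

Step 7
Reactants: 14 methyl (5S)-5-methyl-3,7-dioxo-2,8-bis[(2R,3S)-2,3,5-trimethyl-6-oxo-3,6-dihydro-2H-pyran-4-yl]octanoate
Product: 17 (3R,4S)-7-[(1S)-1-{2,6-dihydroxy-4-[(2S,3R)-3-hydroxybutan-2-yl]-3-methylphenyl}ethyl]-6,8-dihydroxy-3,4,5-trimethyl-3,4-dihydro-1H-isochromen-1-one, via open-chain bis(hydroxy enoate) 15 (not isolated), via bis-resorcinol methyl ester 16 (not isolated)
Conditions: NaOMe (10 equiv), MeOH, 65 °C; then 2 M aq. HCl, rt → 40 °C
Reagents that add atoms: none
Why: Methoxide transesterifies both dihydropyranones to methyl enoates with free C3/C3′ alkoxides, the delocalized anions at C8a and C8a′ allow E/Z equilibration about C4a=C5, and the ketone enolates at C7 and C7′ then acylate at the C6 and C6′ esters, each cyclohexenedione tautomerizing irreversibly to a resorcinol before the C3′ hydroxyl lactonizes onto the C8a′ ester. The closest known reaction type is the Michael–Claisen (dimedone or dihydroresorcinol) annulation and its alkyne-level variants that give resorcinols directly from 5-oxo-2-enoates. Ring A and ring B each close in a 6-(enolexo)-exo-trig Claisen (Dieckmann) mode, and the lactone ring closes 6-exo-trig by acyl transfer. No stereocentre is created: C3/C4, C3′/C4′ and the bridging carbon are carried through, C4 and C4′ being shielded from γ-deprotonation because the far more acidic C8a and C8a′ sites are ionized first, and retro-Michael loss of the bridging centre should be outrun by cyclization. The step needs C-acylation at C7/C7′ rather than enol O-acylation (2-pyranone formation) or aldol reaction between the two 1,5-related ketones; O-acylation is reversible under methoxide whereas aromatization is not, and both ketones are masked as stabilized enolates.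

Step 8
Reactants: 17 (3R,4S)-7-[(1S)-1-{2,6-dihydroxy-4-[(2S,3R)-3-hydroxybutan-2-yl]-3-methylphenyl}ethyl]-6,8-dihydroxy-3,4,5-trimethyl-3,4-dihydro-1H-isochromen-1-one
Product: 19 dicitrinone H, (3R,4S)-6,8-dihydroxy-7-[(1R)-1-[(3R,4S)-6-hydroxy-3,4,5-trimethyl-8-oxo-4,8-dihydro-3H-isochromen-7-yl]ethyl]-3,4,5-trimethyl-3,4-dihydro-1H-isochromen-1-one, via cyclic ethyl acetal 18 (not isolated)
Conditions: HC(OEt)3 (10 equiv), TFA (2 equiv), CH2Cl2, 0 °C → rt; then 1 M aq. HCl, rt
Reagents that add atoms: triethyl orthoformate, CCOC(OCC)OCC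
Why: Electrophilic formylation by the dialkoxycarbenium ion at C8a, the only unsubstituted aromatic carbon of 17 (para to C6–OH, ortho to C8–OH), then acetalization by the C3 hydroxyl and acid-induced loss of ethanol should give the quinone methide with no stereocentre affected.

Compound list
1 | ethyl (R)-3-hydroxybutanoate | CCOC(=O)C[C@@H](C)O | starting material
2 | ethyl (2R,3R)-3-hydroxy-2-methylbutanoate | CCOC(=O)[C@H](C)[C@@H](C)O | intermediate
3 | tert-butyl propionate | CCC(=O)OC(C)(C)C | starting material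
4 | tert-butyl (4R,5R)-5-hydroxy-2,4-dimethyl-3-oxohexanoate (C2 epimers) | CC(C(=O)OC(C)(C)C)C(=O)[C@H](C)[C@@H](C)O | intermediate
5 | (5R,6R)-4-hydroxy-3,5,6-trimethyl-5,6-dihydro-2H-pyran-2-one | CC1=C(O)[C@H](C)[C@@H](C)OC1=O | intermediate
6 | (5R,6R)-3,5,6-trimethyl-2-oxo-5,6-dihydro-2H-pyran-4-yl trifluoromethanesulfonate | CC1=C(OS(=O)(=O)C(F)(F)F)[C@H](C)[C@@H](C)OC1=O | intermediate
7 | (R)-5-methoxy-3-methyl-5-oxopentanoic acid | COC(=O)C[C@H](C)CC(=O)O | starting material
8 | potassium 3-methoxy-3-oxopropanoate | COC(=O)CC(=O)[O-].[K+] | starting material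
9 | methyl (3R)-5-(1H-imidazol-1-yl)-3-methyl-5-oxopentanoate | COC(=O)C[C@H](C)CC(=O)n1ccnc1 | intermediate
10 | dimethyl (3R)-3-methyl-5-oxoheptanedioate | COC(=O)C[C@H](C)CC(=O)CC(=O)OC | intermediate
11 | tert-butyl acetate | CC(=O)OC(C)(C)C | starting material
12 | 1-tert-butyl 9-methyl (5R)-5-methyl-3,7-dioxononanedioate | CC(C)(C)OC(=O)CC(=O)C[C@H](C)CC(=O)CC(=O)OC | intermediate
13 | 1-tert-butyl 9-methyl (5R)-5-methyl-3,7-dioxo-2,8-bis[(2R,3S)-2,3,5-trimethyl-6-oxo-3,6-dihydro-2H-pyran-4-yl]nonanedioate (epimers at C2 and C8) | CC(C)(C)OC(=O)C(C(=O)C[C@H](C)CC(=O)C(C(=O)OC)C1=C(C)C(=O)O[C@H](C)[C@H]1C)C1=C(C)C(=O)O[C@H](C)[C@H]1C | intermediate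
14 | methyl (5S)-5-methyl-3,7-dioxo-2,8-bis[(2R,3S)-2,3,5-trimethyl-6-oxo-3,6-dihydro-2H-pyran-4-yl]octanoate (epimers at C2) | O=C(CC1=C(C)C(=O)O[C@H](C)[C@H]1C)C[C@H](C)CC(=O)C(C(=O)OC)C1=C(C)C(=O)O[C@H](C)[C@H]1C | intermediate
15 | open-chain bis(hydroxy enoate): the trimethyl ester formed by methanolysis of both lactones of 14, each alkene bearing a (2S,3R)-3-hydroxybutan-2-yl group (E/Z mixtures) | COC(=O)C(C)=C(CC(=O)C[C@H](C)CC(=O)C(C(=O)OC)C(=C(C)C(=O)OC)[C@H](C)[C@@H](C)O)[C@H](C)[C@@H](C)O | intermediate
16 | methyl 3-[(1S)-1-{2,6-dihydroxy-4-[(2S,3R)-3-hydroxybutan-2-yl]-3-methylphenyl}ethyl]-2,4-dihydroxy-6-[(2S,3R)-3-hydroxybutan-2-yl]-5-methylbenzoate | Cc1c(O)c([C@H](C)c2c(O)c(C)c([C@H](C)[C@@H](C)O)c(C(=O)OC)c2O)c(O)cc1[C@H](C)[C@@H](C)O | intermediate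
17 | (3R,4S)-7-[(1S)-1-{2,6-dihydroxy-4-[(2S,3R)-3-hydroxybutan-2-yl]-3-methylphenyl}ethyl]-6,8-dihydroxy-3,4,5-trimethyl-3,4-dihydro-1H-isochromen-1-one | Cc1c(O)c([C@H](C)c2c(O)c(C)c3c(c2O)C(=O)O[C@H](C)[C@H]3C)c(O)cc1[C@H](C)[C@@H](C)O | intermediate
18 | (3R,4S)-7-[(1S)-1-[(3R,4S)-1-ethoxy-6,8-dihydroxy-3,4,5-trimethyl-3,4-dihydro-1H-isochromen-7-yl]ethyl]-6,8-dihydroxy-3,4,5-trimethyl-3,4-dihydro-1H-isochromen-1-one (C1 epimers) | CCOC1O[C@H](C)[C@@H](C)c2c(C)c(O)c([C@H](C)c3c(O)c(C)c4c(c3O)C(=O)O[C@H](C)[C@H]4C)c(O)c21 | intermediate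
19 | dicitrinone H | CC1=C2C(=CO[C@H](C)[C@H]2C)C(=O)C([C@H](C)c2c(O)c(C)c3c(c2O)C(=O)O[C@H](C)[C@H]3C)=C1O | target

Total step count: 8. Longest linear sequence: 6 steps (steps 1, 2, 3, 6, 7, 8 from compound 1; the branch from 7 joins at step 6).

Steps most likely to fail

Step 7. The lactone rings hold C6 and C6′ trans to C8a and C8a′, so cyclization depends on methanolysis and E/Z equilibration. If these are slow, the stabilized anions may divert to enol O-acylation, ring B (the more stabilized C8a′ anion) may lag behind ring A, and C4/C4′ may epimerize by γ-deprotonation. The fallback carries the triketide unit as an acyclic Z-enol triflate; it sets out from 2 (and uses 12) and returns at 17. Compound 2 is silylated (TBSCl, imidazole) to ethyl (2R,3R)-3-[(tert-butyldimethylsilyl)oxy]-2-methylbutanoate F1. F1 is condensed with the lithium enolate of methyl propionate to methyl (4R,5R)-5-[(tert-butyldimethylsilyl)oxy]-2,4-dimethyl-3-oxohexanoate F2. F2 is converted through its chelated sodium enolate (NaH, then Tf2O) into methyl (2Z,4R,5R)-5-[(tert-butyldimethylsilyl)oxy]-2,4-dimethyl-3-{[(trifluoromethyl)sulfonyl]oxy}hex-2-enoate F3, in which the ester is already cis to the leaving group. Double addition–elimination of the bis-enolate of 12 to F3 with retention gives the tert-butyl ester bis-adduct F4 (not isolated). Brief TFA treatment decarboxylates it to the open-chain (E,Z)-keto triester F5; any silyl loss here is harmless, since the hydroxyl is trans to the ester. NaOMe in MeOH then effects the same double Claisen cyclization without lactone opening or alkene isomerization, giving the bis-silyl ether of the bis-resorcinol methyl ester F6. Aqueous HCl removes both silyl groups and closes the lactone to 17.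

Step 6. The double substitution at a tetrasubstituted, flanked vinylic carbon may be slow, allowing O-attack of the enolate, triflyl transfer to the enolate or hydrolysis of the triflate to compete. The fallback replaces addition–elimination at carbon by a copper-mediated cross-coupling; it sets out from 5 (and 12) and returns at 14. Lactone 5 is converted with oxalyl bromide and catalytic DMF into (5R,6R)-4-bromo-3,5,6-trimethyl-5,6-dihydro-2H-pyran-2-one F7. Both β-keto ester sites of 12 are then C-vinylated with F7 in a Hurtley-type coupling (CuI, L-proline, Cs2CO3, DMSO, 60 °C). The resulting 13 is decarboxylated with TFA as before to give 14.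

Step 8. Under acid the doubly benzylic bridging carbon between two resorcinol-type rings may ionize (retro-Friedel–Crafts), which would epimerize or cleave the dimer, and the quinone methide may add nucleophiles during work-up. The fallback formylates under basic conditions; it sets out from 17 and returns at 19. Casnati–Skattebøl ortho-formylation (MgCl2, Et3N, paraformaldehyde, MeCN, reflux) through the magnesium phenoxide should place the formyl group at C8a, the only free ortho position, giving (3R,4S)-7-[(1S)-1-{3-formyl-2,6-dihydroxy-4-[(2S,3R)-3-hydroxybutan-2-yl]-5-methylphenyl}ethyl]-6,8-dihydroxy-3,4,5-trimethyl-3,4-dihydro-1H-isochromen-1-one F8 (in equilibrium with its lactol). Dehydration over 4 Å molecular sieves with a trace of pyridinium p-toluenesulfonate gives 19.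

Further compounds
F1 | step 7 | ethyl (2R,3R)-3-[(tert-butyldimethylsilyl)oxy]-2-methylbutanoate | CCOC(=O)[C@H](C)[C@@H](C)O[Si](C)(C)C(C)(C)C
F2 | step 7 | methyl (4R,5R)-5-[(tert-butyldimethylsilyl)oxy]-2,4-dimethyl-3-oxohexanoate (C2 epimers) | COC(=O)C(C)C(=O)[C@H](C)[C@@H](C)O[Si](C)(C)C(C)(C)C
F3 | step 7 | methyl (2Z,4R,5R)-5-[(tert-butyldimethylsilyl)oxy]-2,4-dimethyl-3-{[(trifluoromethyl)sulfonyl]oxy}hex-2-enoate | COC(=O)/C(C)=C(\OS(=O)(=O)C(F)(F)F)[C@H](C)[C@@H](C)O[Si](C)(C)C(C)(C)C
F4 | step 7 | tert-butyl ester bis-adduct of 12 with two molecules of F3 (both alkenes Z, silyl ethers retained) | CC(C)(C)OC(=O)C(C(=O)C[C@H](C)CC(=O)C(C(=O)OC)/C(=C(/C)C(=O)OC)[C@H](C)[C@@H](C)O[Si](C)(C)C(C)(C)C)/C(=C(/C)C(=O)OC)[C@H](C)[C@@H](C)O[Si](C)(C)C(C)(C)C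
F5 | step 7 | open-chain (E,Z)-keto triester, the bis(tert-butyldimethylsilyl) ether of 15 with defined alkene geometry | COC(=O)/C(C)=C(\CC(=O)C[C@H](C)CC(=O)C(C(=O)OC)/C(=C(/C)C(=O)OC)[C@H](C)[C@@H](C)O[Si](C)(C)C(C)(C)C)[C@H](C)[C@@H](C)O[Si](C)(C)C(C)(C)C
F6 | step 7 | bis(tert-butyldimethylsilyl) ether of bis-resorcinol methyl ester 16 | Cc1c(O)c([C@H](C)c2c(O)c(C)c([C@H](C)[C@@H](C)O[Si](C)(C)C(C)(C)C)c(C(=O)OC)c2O)c(O)cc1[C@H](C)[C@@H](C)O[Si](C)(C)C(C)(C)C
F7 | step 6 | (5R,6R)-4-bromo-3,5,6-trimethyl-5,6-dihydro-2H-pyran-2-one | CC1=C(Br)[C@H](C)[C@@H](C)OC1=O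
F8 | step 8 | (3R,4S)-7-[(1S)-1-{3-formyl-2,6-dihydroxy-4-[(2S,3R)-3-hydroxybutan-2-yl]-5-methylphenyl}ethyl]-6,8-dihydroxy-3,4,5-trimethyl-3,4-dihydro-1H-isochromen-1-one | Cc1c(O)c([C@H](C)c2c(O)c(C)c3c(c2O)C(=O)O[C@H](C)[C@H]3C)c(O)c(C=O)c1[C@H](C)[C@@H](C)O
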